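Target is made in a chain, and its amount depends on how often the first chain carrier meets partner before transfer agent ends that chain.

    initiator → 2 initiating radical (k1 = 1.5 × 10⁻⁴ s⁻¹)
    2 second chain carrier → ended chains A (k2 = 1.4 × 10⁷ M⁻¹ s⁻¹)
    transfer agent + first chain carrier → side product + idle radical (k3 = 37000 M⁻¹ s⁻¹)
    partner + released group ⇌ idle adduct, settled at all times (K4 = 75 M⁻¹)
    starting material + second chain carrier → released group + first chain carrier (k5 = 8800 M⁻¹ s⁻¹)
    2 idle radical → ended radicals (k6 = 6 × 10⁷ M⁻¹ s⁻¹)
    2 first chain carrier → ended chains B (k7 = 5 × 10⁸ M⁻¹ s⁻¹)
    partner + first chain carrier → target + second chain carrier (k8 = 4100 M⁻¹ s⁻¹)
    starting material + initiating radical → capped initiator + first chain carrier (k9 = 59000 M⁻¹ s⁻¹)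

all flasks: starting material 20 mM; transfer agent 1.00 mM; initiator 0.60 mM; time 2.5 h

| charge | partner |
|---|---|
| Saturday's | 78.0 mM |
| Tuesday's | 60.0 mM |

- percentages count the starting material that a species holds: one ended chains B counts as two
- released group is meant together with its idle adduct
- a step written with two of one species runs at k times the square of its concentration and takes two of it each time
- run time (Saturday's): 2.5 h

* part of the starting material that has reacted at the end, Saturday's
* part of the starting material that has reacted at the end, Tuesday's
* what raising the concentration of partner from its lowest to its highest value here does to the part of the starting material that has reacted (changes below 5 percentage points count as none) (it falls / no change / it rises)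

Follow one first chain carrier. With partner it gives target and second chain carrier, which takes starting material and returns a first chain carrier. With transfer agent it gives side product and idle radical, and the chain is over. Carry the selectivity factor, the rate constant with partner over the rate constant with transfer agent, 0.111. Its zero of scale is the value one, a carrier that picks by concentration, which gives odds of 78.0 in Saturday's flask. The factor cuts these to 8.64 targets per chain ended, the chain length. Now count chains: by 2.5 h the initiator has started 0.889 mM of them, each taking one starting material at its start. At constant odds, Saturday's flask reaches 42.9% reacted.

Object to that: each chain ended on transfer agent eats one of it, and 0.889 mM is a big bite from 1.00 mM. The two takers share one carrier, so the logarithm of the fall in [partner] is the selectivity factor times the logarithm of the fall in [transfer agent]. Reckoned with every chain ended on transfer agent, and with [partner] falling along the way, this law gives Saturday's target as 16.9 mM.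

Object again: first chain carrier also couples with itself. At the start that takes about 13.1% of the started chains. This share goes as the rate of starting over [transfer agent] squared, so with both at 0.5 of their start it is 26.2%. Take the mean, 19.7%, and [transfer agent] ends near 0.286 mM.

Object once more: released group binds partner as idle adduct, a share of 85.4% at Saturday's charge and 81.8% at Tuesday's. Each target therefore costs one partner plus that share, and this multiplies the logarithm for partner. Solved, target comes to 9.53 mM in Saturday's flask and 7.35 mM in Tuesday's. Adding the started chains, I commit to 52.1% for Saturday's and 41.2% for Tuesday's, and for the trend, it rises.

The forecast gives 58% for Saturday's, 47% for Tuesday's and it rises for the trend, holding that “conversion scales roughly with partner”.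

The simulation gives 53.9% for Saturday's and 43.2% for Tuesday's, and it rises by 11 percentage points.

Saturday's flask is not at rest at 2.5 h: 25.9% of its initiator remains, and with 27.1% of its transfer agent left, the odds have climbed from 8.64 to 24.5. At 25.0 h the reacted part stands at 93.9% in Saturday's flask and 80.1% in Tuesday's. Now read Saturday's flask at 40 min: 0.363 mM started at the opening odds gives 15.7% target and 17.5% reacted. The simulation shows 15.7% and 17.5%.

The numbers of this flask were drawn at random within sensible limits; no experiment stands behind them.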